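**Assumption:** the target SMILES has no stereocentre and no stereogenic double bond. Ebenfuran VI is therefore achiral and no enantioselective step is needed. The stereocentres in 15, 19 and 20 are transient, racemic and erased by step 13.

## Retrosynthetic overview
1. Ebenfuran VI comes from its 4,4'-di-O-benzyl ether. The tertiary alcohol comes from MeMgBr addition to a C5 propanoate ester, done while the 3-CHO is held at the CH2OH level.
2. The furan ring is the last ring formed. It arises by acid cyclodehydration of an α-aryl-β-keto acetal, which comes from an iodine(III) 1,2-aryl shift of a chalcone.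
3. The key C–C bond is the chalcone Cα–Cβ bond. It is made by a Claisen–Schmidt aldol condensation of 4-benzyloxy-2-methoxyacetophenone with a fully substituted benzaldehyde.
4. The aldehyde comes from 2,4,6-trimethoxybenzaldehyde by HWE olefination, hydrogenation, Vilsmeier formylation and ortho-demethylation. A temporary dihydrocoumarin lactone (first ring, opened again) tells the two ortho phenols apart.
5. The ketone comes from 2,4-dihydroxyacetophenone by 4-O-benzylation and then 2-O-methylation.

## Route

**Step 1**
Reactants: 1 2,4-dihydroxyacetophenone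
Product: 2 4-(benzyloxy)-2-hydroxyacetophenone
Conditions: BnBr (1.05 equiv), K2CO3 (1.1 equiv), acetone, reflux
Reagents that add atoms: benzyl bromide BrCc1ccccc1
Why: Williamson etherification is selective for the 4-OH because the 2-OH is hydrogen-bonded to the ketone and far less nucleophilic.

**Step 2**
Reactants: 2 4-(benzyloxy)-2-hydroxyacetophenone
Product: 3 4-(benzyloxy)-2-methoxyacetophenone
Conditions: MeI (2 equiv), K2CO3, DMF, 40 °C
Reagents that add atoms: iodomethane CI
Why: Williamson O-methylation of the one remaining (chelated) phenol goes to completion with excess MeI in a dipolar aprotic solvent.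

**Step 3**
Reactants: 4 2,4,6-trimethoxybenzaldehyde
Product: 5 methyl (E)-3-(2,4,6-trimethoxyphenyl)acrylate
Conditions: (MeO)2P(O)CH2CO2Me, NaH, THF, 0 °C → rt
Reagents that add atoms: trimethyl phosphonoacetate COC(=O)CP(=O)(OC)OC
Why: Horner–Wadsworth–Emmons olefination of a non-enolisable aldehyde gives the E-cinnamate cleanly, and the alkene geometry is erased in the next step.

**Step 4**
Reactants: 5 methyl (E)-3-(2,4,6-trimethoxyphenyl)acrylate
Product: 6 methyl 3-(2,4,6-trimethoxyphenyl)propanoate
Conditions: H2 (1 atm), 10% Pd/C, MeOH, rt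
Reagents that add atoms: none
Why: Catalytic hydrogenation saturates the conjugated alkene while the aryl methyl ethers and the ester are inert.

**Step 5**
Reactants: 6 methyl 3-(2,4,6-trimethoxyphenyl)propanoate
Product: 8 methyl 3-(3-formyl-2,4,6-trimethoxyphenyl)propanoate, via aryl iminium dichlorophosphate 7 (not isolated)
Conditions: POCl3 (1.3 equiv), DMF, 0 °C → rt; then ice–H2O
Reagents that add atoms: N,N-dimethylformamide CN(C)C=O; water O
Why: Vilsmeier–Haack formylation of this symmetric, strongly activated arene can give only one mono-aldehyde, and the first formyl group deactivates the ring against a second attack.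

**Step 6**
Reactants: 8 methyl 3-(3-formyl-2,4,6-trimethoxyphenyl)propanoate
Product: 10 7-hydroxy-5-methoxy-2-oxochromane-8-carbaldehyde, via dihydroxy ester 9 (not isolated)
Conditions: AlCl3 (5 equiv), CH2Cl2, 0 °C → reflux; 1 M HCl; crude, p-TsOH·H2O (5 mol %), PhMe, reflux
Reagents that add atoms: none
Why: Chelation-controlled Lewis-acid ether cleavage removes only the two methyl ethers ortho to the aldehyde, and the acid-catalysed lactonisation can engage only the phenol next to the propanoate chain, so the two ortho phenols are differentiated without ambiguity.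

**Step 7**
Reactants: 10 7-hydroxy-5-methoxy-2-oxochromane-8-carbaldehyde
Product: 11 5-methoxy-7-(methoxymethoxy)-2-oxochromane-8-carbaldehyde
Conditions: MOMCl (2 equiv), i-Pr2NEt (3 equiv), CH2Cl2, 0 °C → reflux
Reagents that add atoms: chloromethyl methyl ether COCCl
Why: O-alkylation of the only free phenol with the highly reactive α-chloro ether (MOM protection) proceeds under amine base, which leaves the aryl lactone closed.

**Step 8**
Reactants: 11 5-methoxy-7-(methoxymethoxy)-2-oxochromane-8-carbaldehyde
Product: 13 methyl 3-[2-(benzyloxy)-3-formyl-6-methoxy-4-(methoxymethoxy)phenyl]propanoate, via sodium phenoxide ester 12 (not isolated)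
Conditions: NaOMe (1.05 equiv), MeOH, 0 °C → rt; evaporate; BnBr (1.3 equiv), DMF, 50 °C
Reagents that add atoms: sodium methoxide C[O-].[Na+]; benzyl bromide BrCc1ccccc1
Why: Methoxide transesterification opens the aryl lactone to the much weaker base, the ortho-formyl phenoxide, which is then capped by Williamson benzylation.

**Step 9 (key step)**
Reactants: 13 methyl 3-[2-(benzyloxy)-3-formyl-6-methoxy-4-(methoxymethoxy)phenyl]propanoate; 3 4-(benzyloxy)-2-methoxyacetophenone
Product: 17 (E)-3-[2-(benzyloxy)-3-{3-[4-(benzyloxy)-2-methoxyphenyl]-3-oxoprop-1-en-1-yl}-6-methoxy-4-(methoxymethoxy)phenyl]propanoic acid, via potassium carboxylate aldehyde 14 (not isolated), via potassium aldol carboxylate 15 (not isolated), via potassium chalcone carboxylate 16 (not isolated)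
Conditions: KOH (50% aq, 10 equiv), MeOH, rt, 1 h; add 3 (1.1 equiv), rt → 40 °C, 48 h; cold 1 M HCl to pH 4
Reagents that add atoms: potassium hydroxide [K+].[OH-]
Why: In this Claisen–Schmidt crossed aldol condensation only the ketone can enolise and only the aldehyde is a good acceptor, E1cB dehydration of the racemic aldol pulls the equilibrium to the conjugated E-enone, and the unavoidable ester saponification is simply taken to completion (MOM and Bn are base-stable).

**Step 10**
Reactants: 17 chalcone acid
Product: 18 methyl (E)-3-[2-(benzyloxy)-3-{3-[4-(benzyloxy)-2-methoxyphenyl]-3-oxoprop-1-en-1-yl}-6-methoxy-4-(methoxymethoxy)phenyl]propanoate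
Conditions: MeI (1.5 equiv), K2CO3, DMF, rt
Reagents that add atoms: iodomethane CI
Why: SN2 O-alkylation of the carboxylate restores the methyl ester under mild, non-acidic conditions that touch neither the enone nor the MOM group.

**Step 11**
Reactants: 18 chalcone methyl ester
Product: 19 methyl 3-[2-(benzyloxy)-3-{1-[4-(benzyloxy)-2-methoxyphenyl]-3,3-dimethoxy-1-oxopropan-2-yl}-6-methoxy-4-(methoxymethoxy)phenyl]propanoate (racemic)
Conditions: PhI(OH)OTs (1.2 equiv), MeOH–CH2Cl2 (3:1), 0 °C → rt
Reagents that add atoms: methanol CO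
Why: In this hypervalent-iodine oxidative chalcone rearrangement, iodine(III) and MeOH add across the alkene and reductive loss of PhI drives a 1,2-shift of the very electron-rich trialkoxyaryl group from Cβ to Cα, the resulting oxocarbenium ion is trapped as the dimethyl acetal, and the new stereocentre is racemic and erased in step 13.

**Step 12**
Reactants: 19 rearranged keto acetal
Product: 20 methyl 3-{4-(benzyloxy)-3-[4-(benzyloxy)-2-methoxybenzoyl]-2,6-dimethoxy-2,3-dihydro-1-benzofuran-5-yl}propanoate (racemic, mainly trans)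
Conditions: p-TsOH·H2O (0.1 equiv), MeOH, rt
Reagents that add atoms: none
Why: Acid-catalysed transacetalisation in methanol strips the MOM group as dimethoxymethane, so no formaldehyde electrophile is left near the electron-rich ring, and the freed phenol closes on the dimethyl acetal to a five-membered cyclic mixed acetal whose two racemic stereocentres are erased in the next step.

**Step 13**
Reactants: 20 2-methoxy-3-aroyl-2,3-dihydrobenzofuran
Product: 21 methyl 3-{4-(benzyloxy)-2-[4-(benzyloxy)-2-methoxyphenyl]-3-formyl-6-methoxy-1-benzofuran-5-yl}propanoate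
Conditions: p-TsOH·H2O (1 equiv), (CF3)2CHOH, rt, 30 min
Reagents that add atoms: none
Why: In strongly ionising, non-nucleophilic HFIP the cyclic acetal reopens, the phenol recloses on the protonated aryl ketone and loss of water gives the aromatic 2-aryl-3-formylbenzofuran (ring-opening/cyclodehydration), a path also favoured here because a formyl group suffers less peri strain against the 4-benzyloxy group than an aroyl group would.

**Step 14**
Reactants: 21 3-formylbenzofuran ester
Product: 22 methyl 3-{4-(benzyloxy)-2-[4-(benzyloxy)-2-methoxyphenyl]-3-(hydroxymethyl)-6-methoxy-1-benzofuran-5-yl}propanoate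
Conditions: NaBH4 (1.5 equiv), THF–MeOH, 0 °C
Reagents that add atoms: none
Why: Chemoselective borohydride reduction takes the aldehyde to the alcohol at 0 °C while the methyl ester is untouched, which removes the competing electrophile before the Grignard step.

**Step 15**
Reactants: 22 hydroxymethyl ester
Product: 24 4-{4-(benzyloxy)-2-[4-(benzyloxy)-2-methoxyphenyl]-3-(hydroxymethyl)-6-methoxy-1-benzofuran-5-yl}-2-methylbutan-2-ol, via methyl ketone magnesium alkoxide 23 (not isolated)
Conditions: MeMgBr (5 equiv), THF, 0 °C → rt; sat. aq NH4Cl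
Reagents that add atoms: methylmagnesium bromide C[Mg]Br
Why: Double Grignard addition to the unhindered ester gives the tertiary alcohol, one further equivalent merely deprotonates the primary alcohol, and the ethers are inert.

**Step 16**
Reactants: 24 diol
Product: 25 4-(benzyloxy)-2-[4-(benzyloxy)-2-methoxyphenyl]-5-(3-hydroxy-3-methylbutyl)-6-methoxy-1-benzofuran-3-carbaldehyde
Conditions: activated MnO2 (15 equiv), CH2Cl2, rt
Reagents that add atoms: none
Why: MnO2 oxidation is specific for the activated heterobenzylic primary alcohol, stops at the aldehyde and cannot oxidise the tertiary alcohol.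

**Step 17**
Reactants: 25 di-O-benzyl ebenfuran VI
Product: 26 ebenfuran VI, 4-hydroxy-2-(4-hydroxy-2-methoxyphenyl)-5-(3-hydroxy-3-methylbutyl)-6-methoxy-1-benzofuran-3-carbaldehyde
Conditions: H2 (1 atm), 10% Pd/C, EtOAc, rt, stopped at full conversion
Reagents that add atoms: none
Why: Neutral catalytic hydrogenolysis cleaves both aryl benzyl ethers without acid, so no chroman can form from the tertiary alcohol, and the push–pull 3-formyl group (a vinylogous ester) and the tetrasubstituted furan double bond are reduced much more slowly.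

## Compound list
1 | 2,4-dihydroxyacetophenone | CC(=O)c1ccc(O)cc1O | starting material
2 | 4-(benzyloxy)-2-hydroxyacetophenone | CC(=O)c1ccc(OCc2ccccc2)cc1O | intermediate
3 | 4-(benzyloxy)-2-methoxyacetophenone | CC(=O)c1ccc(OCc2ccccc2)cc1OC | intermediate
4 | 2,4,6-trimethoxybenzaldehyde | COc1cc(OC)c(C=O)c(OC)c1 | starting material
5 | methyl (E)-3-(2,4,6-trimethoxyphenyl)acrylate | COC(=O)/C=C/c1c(OC)cc(OC)cc1OC | intermediate
6 | methyl 3-(2,4,6-trimethoxyphenyl)propanoate | COC(=O)CCc1c(OC)cc(OC)cc1OC | intermediate
7 | aryl iminium dichlorophosphate (not isolated) | COC(=O)CCc1c(OC)cc(OC)c(C=[N+](C)C)c1OC.[O-]P(=O)(Cl)Cl | intermediate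
8 | methyl 3-(3-formyl-2,4,6-trimethoxyphenyl)propanoate | COC(=O)CCc1c(OC)cc(OC)c(C=O)c1OC | intermediate
9 | methyl 3-(3-formyl-2,4-dihydroxy-6-methoxyphenyl)propanoate (not isolated) | COC(=O)CCc1c(OC)cc(O)c(C=O)c1O | intermediate
10 | 7-hydroxy-5-methoxy-2-oxochromane-8-carbaldehyde | O=C1CCc2c(OC)cc(O)c(C=O)c2O1 | intermediate
11 | 5-methoxy-7-(methoxymethoxy)-2-oxochromane-8-carbaldehyde | O=C1CCc2c(OC)cc(OCOC)c(C=O)c2O1 | intermediate
12 | sodium 2-formyl-5-methoxy-6-(3-methoxy-3-oxopropyl)-3-(methoxymethoxy)phenoxide (not isolated) | [Na+].[O-]c1c(CCC(=O)OC)c(OC)cc(OCOC)c1C=O | intermediate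
13 | methyl 3-[2-(benzyloxy)-3-formyl-6-methoxy-4-(methoxymethoxy)phenyl]propanoate | COC(=O)CCc1c(OC)cc(OCOC)c(C=O)c1OCc1ccccc1 | intermediate
14 | potassium 3-[2-(benzyloxy)-3-formyl-6-methoxy-4-(methoxymethoxy)phenyl]propanoate (not isolated) | [K+].[O-]C(=O)CCc1c(OC)cc(OCOC)c(C=O)c1OCc1ccccc1 | intermediate
15 | potassium salt of the racemic β-hydroxy ketone aldol adduct (not isolated) | [K+].[O-]C(=O)CCc1c(OC)cc(OCOC)c(C(O)CC(=O)c2ccc(OCc3ccccc3)cc2OC)c1OCc1ccccc1 | intermediate
16 | potassium salt of the (E)-chalcone acid (not isolated) | [K+].[O-]C(=O)CCc1c(OC)cc(OCOC)c(/C=C/C(=O)c2ccc(OCc3ccccc3)cc2OC)c1OCc1ccccc1 | intermediate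
17 | (E)-chalcone acid | OC(=O)CCc1c(OC)cc(OCOC)c(/C=C/C(=O)c2ccc(OCc3ccccc3)cc2OC)c1OCc1ccccc1 | intermediate
18 | (E)-chalcone methyl ester | COC(=O)CCc1c(OC)cc(OCOC)c(/C=C/C(=O)c2ccc(OCc3ccccc3)cc2OC)c1OCc1ccccc1 | intermediate
19 | α-aryl-β-keto dimethyl acetal (racemic) | COC(=O)CCc1c(OC)cc(OCOC)c(C(C(OC)OC)C(=O)c2ccc(OCc3ccccc3)cc2OC)c1OCc1ccccc1 | intermediate
20 | 2-methoxy-3-aroyl-2,3-dihydrobenzofuran (racemic, mainly trans) | COC(=O)CCc1c(OC)cc2OC(OC)C(C(=O)c3ccc(OCc4ccccc4)cc3OC)c2c1OCc1ccccc1 | intermediate
21 | 2-aryl-3-formylbenzofuran ester | COC(=O)CCc1c(OC)cc2oc(-c3ccc(OCc4ccccc4)cc3OC)c(C=O)c2c1OCc1ccccc1 | intermediate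
22 | 3-(hydroxymethyl)benzofuran ester | COC(=O)CCc1c(OC)cc2oc(-c3ccc(OCc4ccccc4)cc3OC)c(CO)c2c1OCc1ccccc1 | intermediate
23 | methyl ketone as bromomagnesium alkoxide (not isolated) | CC(=O)CCc1c(OC)cc2oc(-c3ccc(OCc4ccccc4)cc3OC)c(CO[Mg]Br)c2c1OCc1ccccc1 | intermediate
24 | primary/tertiary diol | CC(C)(O)CCc1c(OC)cc2oc(-c3ccc(OCc4ccccc4)cc3OC)c(CO)c2c1OCc1ccccc1 | intermediate
25 | 4,4'-di-O-benzyl ebenfuran VI | CC(C)(O)CCc1c(OC)cc2oc(-c3ccc(OCc4ccccc4)cc3OC)c(C=O)c2c1OCc1ccccc1 | intermediate
26 | ebenfuran VI (achiral) | COc1cc(O)ccc1-c1oc2cc(OC)c(CCC(C)(C)O)c(O)c2c1C=O | target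

## Totals
Total step count: 17.
Longest linear sequence: 15 steps (steps 3–17, from 4). Steps 1–2 form the two-step side branch to 3.

## Three steps most likely to fail

**Step 11 (oxidative 1,2-aryl shift).**
- Risks: MOM loss before oxidation, which would expose a phenol to iodine(III), or over-oxidation of the trialkoxyarene.
- The fallback sets out from 18 and returns at 19, and it keeps electrophilic oxidants away from the arene.
- Nucleophilic Weitz–Scheffer epoxidation of 18 with t-BuOOH/DBU in toluene spares the ester and gives the racemic trans chalcone epoxide F1.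
- BF3·OEt2 in CH2Cl2 at −78 °C opens the benzylic C–O bond and triggers a 1,2-acyl shift (House–Meinwald type). This gives the racemic α-aryl-β-keto aldehyde F2, which has the same skeleton as the aryl-shift product.
- Acetalisation of F2 with HC(OMe)3/MeOH/PPTS rejoins the route at 19.

**Step 13 (HFIP ring-opening/cyclodehydration).**
- Risks: competing aromatisation to the isomeric 3-aroylbenzofuran, or acid loss of a benzyl ether.
- The fallback sets out from 20 and returns at 21.
- Propane-1,3-dithiol and BF3·OEt2 in CH2Cl2 at −20 °C convert the cyclic mixed acetal into the ring-opened dithiane keto phenol F3. The aldehyde carbon is now locked in a form that does not ionise.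
- Catalytic p-TsOH in toluene at 80 °C then lets the phenol condense with the only electrophile left, the ketone. This gives the 3-(1,3-dithian-2-yl)-2-arylbenzofuran F4.
- Alkylative hydrolysis with MeI/CaCO3 in aqueous MeCN unmasks the aldehyde and rejoins the route at 21.

**Step 17 (hydrogenolysis next to the aldehyde).**
- Risk: over-reduction of the CHO group to CH2OH or CH3.
- The fallback sets out from 21, replaces steps 14–17 and returns at 26. The aldehyde stays masked during both the Grignard addition and the hydrogenolysis.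
- Ethylene glycol and catalytic p-TsOH in toluene (Dean–Stark) give the dioxolane ester F5.
- MeMgBr in THF gives the dioxolane tertiary alcohol F6.
- H2 and Pd/C in EtOAc containing a trace of Et3N give the debenzylated dioxolane F7.
- PPTS in wet acetone at rt hydrolyses the very electron-rich acetal without ionising the tertiary alcohol and delivers 26.

## Further compounds
F1 | step 11 | racemic trans chalcone epoxide | COC(=O)CCc1c(OC)cc(OCOC)c(C2OC2C(=O)c3ccc(OCc4ccccc4)cc3OC)c1OCc1ccccc1
F2 | step 11 | racemic α-aryl-β-keto aldehyde | COC(=O)CCc1c(OC)cc(OCOC)c(C(C=O)C(=O)c2ccc(OCc3ccccc3)cc2OC)c1OCc1ccccc1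
F3 | step 13 | ring-opened dithiane keto phenol (racemic) | COC(=O)CCc1c(OC)cc(O)c(C(C2SCCCS2)C(=O)c3ccc(OCc4ccccc4)cc3OC)c1OCc1ccccc1
F4 | step 13 | 3-(1,3-dithian-2-yl)-2-arylbenzofuran | COC(=O)CCc1c(OC)cc2oc(-c3ccc(OCc4ccccc4)cc3OC)c(C3SCCCS3)c2c1OCc1ccccc1
F5 | step 17 | dioxolane ester | COC(=O)CCc1c(OC)cc2oc(-c3ccc(OCc4ccccc4)cc3OC)c(C3OCCO3)c2c1OCc1ccccc1
F6 | step 17 | dioxolane tertiary alcohol | CC(C)(O)CCc1c(OC)cc2oc(-c3ccc(OCc4ccccc4)cc3OC)c(C3OCCO3)c2c1OCc1ccccc1
F7 | step 17 | debenzylated dioxolane | CC(C)(O)CCc1c(OC)cc2oc(-c3ccc(O)cc3OC)c(C3OCCO3)c2c1O
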